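The seven-membered ring (azulene numbering) holds the fusion carbinol carbon C3a γ,δ to the C6(CH3)(OH)–C7(OAr) pair, a masked C6=C7 alkene, with the quaternary C8a next to C3a. That is a cyclohept-4-enone with an α-quaternary carbon, the retron of a Claisen ring expansion. The precursor is an enantiopure (E)-2-alkylidene-5-methyl-5-vinyltetrahydrofuran, reached from (S)-nerolidol by anti bromoetherification and anti dehydrobromination. Heating joins the vinyl CH2 to the exocyclic enol-ether carbon as the ring C–O bond breaks, giving the carbocycle, the ketone, the ring alkene and the quaternary stereocentre in one operation. A carbonyl-ene closure then builds the five-membered ring, and oxidation of the ring alkene completes the target.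

Key step: step 6

Remark: the target SMILES places the C8a methyl, the C3a hydroxyl and the C3 isopropyl group on one face of the five-membered ring. Compounds 8 to 13 are drawn to that configuration and named systematically with the same azulene locants throughout, not by a trivial name.

Remark: the bromoetherification of step 4 can attack either face of the 6,7-alkene, so the bromoether should form as two diastereomers. Both have the same anti relationship between the ring C5–O centre and the C–Br centre and differ only in how that pair sits relative to ring C2. The number 5 stands for this material as a whole; its name and SMILES show the (2S,5R,2′S) isomer (vinyl and bromoalkyl cis). Step 5 should take both isomers to the same enol ether 6.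

Step 1
Reactants: 1 (2E,6E)-farnesol
Product: 2 (2S,3S)-2,3-epoxyfarnesol
Conditions: Ti(OiPr)4 (5–10 mol%), L-(+)-diethyl tartrate (7–12 mol%), t-BuOOH (anhydrous, in decane), 4 Å molecular sieves, CH2Cl2, −20 °C
Reagents that add atoms: tert-butyl hydroperoxide, CC(C)(C)OO
Why: Sharpless asymmetric epoxidation, in which the complex of Ti(OiPr)4 with the tartrate binds the allylic hydroxyl and delivers the peroxide oxygen to one face of the 2,3-alkene only, which with L-(+)-tartrate should set both new centres as 2S,3S while the two remote alkenes, having no hydroxyl to bind through, stay untouched.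

Step 2
Reactants: 2 (2S,3S)-2,3-epoxyfarnesol
Product: 3 (2R,3S)-3-[(3E)-4,8-dimethylnona-3,7-dien-1-yl]-2-(iodomethyl)-3-methyloxirane
Conditions: I2, PPh3, imidazole, Et2O–MeCN (3:1), 0 °C, dark
Reagents that add atoms: iodine, II
Why: Appel-type (Garegg–Samuelsson) iodination, in which iodide displaces the alkoxyphosphonium group at the primary carbon by SN2 while imidazole buffers the medium, so the acid-sensitive epoxide and its two stereocentres are not touched (the descriptor of the CH–O carbon becomes R only because CH2I now outranks the ring carbon).

Step 3
Reactants: 3 epoxy iodide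
Product: 4 (3S,6E)-nerolidol
Conditions: Zn dust (activated), AcOH (cat.), EtOH, 60 °C
Reagents that add atoms: none
Why: Zinc-mediated reductive ring opening (Boord-type β-elimination), in which Zn inserts into the C–I bond and the alkylzinc iodide expels the epoxide oxygen from the neighbouring carbon to form the vinyl group and the tertiary alkoxide without breaking the C3–O bond, so C3 should keep its configuration (3S).

Step 4
Reactants: 4 (3S,6E)-nerolidol
Product: 5 (2S,5R)-5-[(2S)-2-bromo-6-methylhept-5-en-2-yl]-2-ethenyl-2-methyloxolane
Conditions: NBS (1.05 equiv), CH2Cl2, 0 °C, dark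
Reagents that add atoms: N-bromosuccinimide, O=C1CCC(=O)N1Br
Why: Bromoetherification, in which the bromonium ion of the 6,7-alkene is opened anti by the tertiary hydroxyl in the 5-exo mode, so attack on either alkene face gives the same anti relationship between the new ring C5–O centre and the C–Br centre (the drawn isomer and its (2S,5S,2′R) diastereomer, both covered by the number 5), while the bromonium ion of the 10,11-alkene has no internal nucleophile within reach and the vinyl group is the least nucleophilic alkene.

Step 5
Reactants: 5 bromoether (both diastereomers)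
Product: 6 (2S,5E)-2-ethenyl-2-methyl-5-(6-methylhept-5-en-2-ylidene)oxolane
Conditions: n-Bu4NBr (2 equiv), 2,4,6-collidine (3 equiv), acetone, reflux, dark, Ar; filtration through Et3N-deactivated basic Al2O3 (pentane)
Reagents that add atoms: none
Why: Halide-promoted anti E2 dehydrobromination (E2C-like, Saytzeff-selective) under buffered, non-ionising conditions should remove the ring C–H next to oxygen antiperiplanar to bromine and give the most substituted, oxygen-conjugated alkene, and because both diastereomers of 5 share the same relative configuration at the two reacting carbons, both should converge on the single (E) enol ether with the ring oxygen cis to the methyl group.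

Step 6
Reactants: 6 (E)-enol ether
Product: 7 (2R)-2,5-dimethyl-2-(4-methylpent-3-en-1-yl)cyclohept-4-en-1-one
Conditions: toluene (degassed), 2,4,6-collidine (0.2 equiv), base-washed sealed tube, 180 °C
Reagents that add atoms: none
Why: Concerted suprafacial [3,3]-sigmatropic Claisen rearrangement: the vinyl CH2 bonds to the exocyclic enol-ether carbon while the tertiary allylic C–O bond of the oxolane breaks, through the boat-like bridged transition state that the five-membered ring enforces. The closest known reaction is the thermal ring expansion of 2-alkylidene-5-vinyltetrahydrofurans to cyclohept-4-enones, made from linalool- and nerolidol-type bromoethers. The seven-membered carbocycle is closed by two-carbon ring expansion of the ether ring, not by end-to-end cyclisation, which also forces the new ring alkene to be cis. The only new stereocentre, the quaternary carbon, is controlled by the tertiary ether carbon, because the tethered vinyl group can reach only its own face of the enol ether, and by the (E) geometry, which together should give the R configuration. The step needs complete chirality transfer, which the ring tether and the single alkene geometry secure as long as the amine-buffered, acid-free medium prevents isomerisation of the enol ether.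

Step 7
Reactants: 7 cycloheptenone
Product: 8 (3R,3aS,8aR)-6,8a-dimethyl-3-(prop-1-en-2-yl)-2,3,4,5,8,8a-hexahydroazulen-3a(1H)-ol
Conditions: Me2AlCl (1.5 equiv), CH2Cl2, −78 to 0 °C; aq. NaHCO3
Reagents that add atoms: none
Why: Lewis-acid-promoted intramolecular carbonyl-ene reaction with the tether on the attacking alkene carbon, in which the alkene CH bonds 5-exo to the Me2AlCl-bound ketone from the face on which the quaternary carbon holds the tether, placing the new hydroxyl cis to the angular methyl (cis fusion, 3aS), and a prenyl methyl hydrogen passes to the carbonyl oxygen within the same six-atom array, which is possible only if the isopropenyl group ends cis to that oxygen (3R).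

Step 8
Reactants: 8 isopropenyl hydroazulenol
Product: 9 (3R,3aS,8aR)-6,8a-dimethyl-3-(propan-2-yl)-2,3,4,5,8,8a-hexahydroazulen-3a(1H)-ol
Conditions: H2 (1 atm), RhCl(PPh3)3 (5 mol%), toluene–EtOH (1:1), rt
Reagents that add atoms: none
Why: Homogeneous hydrogenation with RhCl(PPh3)3, which reduces the 1,1-disubstituted isopropenyl alkene much faster than the trisubstituted ring alkene, so no stereocentre is created or disturbed.

Step 9
Reactants: 9 hydroazulenol
Product: 10 (3R,3aS,6S,7R,8aR)-6,7-epoxy-6,8a-dimethyl-3-(propan-2-yl)decahydroazulen-3a-ol (oxirane on the face of the 3a-hydroxyl)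
Conditions: VO(acac)2 (5 mol%), t-BuOOH (1.5 equiv, anhydrous in decane), toluene, 25–40 °C
Reagents that add atoms: tert-butyl hydroperoxide, CC(C)(C)OO
Why: Hydroxyl-directed epoxidation, in which the tertiary fusion hydroxyl binds as an alkoxide to the vanadium of VO(acac)2 and so holds the alkyl peroxide over the transannular 6,7-alkene of a boat-like seven-membered ring, so oxygen should be delivered to the face of the hydroxyl (6S,7R), giving the one epoxide that this hydroxyl cannot open by backside attack.

Step 10
Reactants: 10 epoxy alcohol
Product: 11 (3R,3aS,6R,7R,8aR)-6,8a-dimethyl-3-(propan-2-yl)decahydroazulene-3a,6,7-triol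
Conditions: HClO4 (2 mol%), THF–H2O (3:1), 0 °C to rt
Reagents that add atoms: water, O
Why: Acid-catalysed epoxide hydrolysis of borderline SN2 character, in which water attacks the protonated epoxide at the tertiary carbon C6, which carries most of the positive charge, from the side opposite the leaving oxygen, so C6 is inverted (6R) while C7 keeps its oxygen and configuration, giving the trans 6,7-diol.

Step 11
Reactants: 11 triol; 12 4-methoxybenzoyl chloride
Product: 13 (3R,3aS,6R,7R,8aR)-3a,6-dihydroxy-6,8a-dimethyl-3-(propan-2-yl)decahydroazulen-7-yl 4-methoxybenzoate (CNP0244624.1)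
Conditions: 12 (1.2 equiv), pyridine, DMAP (10 mol%), CH2Cl2, 0 °C to rt
Reagents that add atoms: 4-methoxybenzoyl chloride (12), COc1ccc(C(=O)Cl)cc1
Why: DMAP-catalysed acylation (nucleophilic acyl substitution) that should take place only at the secondary C7 hydroxyl, because both tertiary hydroxyls are far more hindered, with no stereocentre involved.

Compound list
1 | (2E,6E)-farnesol | OC/C=C(\C)CC/C=C(\C)CCC=C(C)C | starting material
2 | (2S,3S)-2,3-epoxyfarnesol | OC[C@@H]1O[C@@]1(C)CC/C=C(\C)CCC=C(C)C | intermediate
3 | (2R,3S)-3-[(3E)-4,8-dimethylnona-3,7-dien-1-yl]-2-(iodomethyl)-3-methyloxirane | IC[C@@H]1O[C@@]1(C)CC/C=C(\C)CCC=C(C)C | intermediate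
4 | (3S,6E)-nerolidol | C=C[C@@](C)(O)CC/C=C(\C)CCC=C(C)C | intermediate
5 | (2S,5R)-5-[(2S)-2-bromo-6-methylhept-5-en-2-yl]-2-ethenyl-2-methyloxolane (drawn isomer of the bromoether; carried on together with its (2S,5S,2′R) diastereomer) | C=C[C@]1(C)CC[C@@H](O1)[C@@](C)(Br)CCC=C(C)C | intermediate
6 | (2S,5E)-2-ethenyl-2-methyl-5-(6-methylhept-5-en-2-ylidene)oxolane | C=C[C@]1(C)CC/C(O1)=C(/C)CCC=C(C)C | intermediate
7 | (2R)-2,5-dimethyl-2-(4-methylpent-3-en-1-yl)cyclohept-4-en-1-one | CC1=CC[C@@](C)(CCC=C(C)C)C(=O)CC1 | intermediate
8 | (3R,3aS,8aR)-6,8a-dimethyl-3-(prop-1-en-2-yl)-2,3,4,5,8,8a-hexahydroazulen-3a(1H)-ol | CC1=CC[C@@]2(C)CC[C@H](C(C)=C)[C@@]2(O)CC1 | intermediate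
9 | (3R,3aS,8aR)-6,8a-dimethyl-3-(propan-2-yl)-2,3,4,5,8,8a-hexahydroazulen-3a(1H)-ol | CC1=CC[C@@]2(C)CC[C@H](C(C)C)[C@@]2(O)CC1 | intermediate
10 | (3R,3aS,6S,7R,8aR)-6,7-epoxy-6,8a-dimethyl-3-(propan-2-yl)decahydroazulen-3a-ol | C[C@@]12O[C@@H]1C[C@@]3(C)CC[C@H](C(C)C)[C@@]3(O)CC2 | intermediate
11 | (3R,3aS,6R,7R,8aR)-6,8a-dimethyl-3-(propan-2-yl)decahydroazulene-3a,6,7-triol | O[C@@H]1C[C@@]2(C)CC[C@H](C(C)C)[C@@]2(O)CC[C@@]1(C)O | intermediate
12 | 4-methoxybenzoyl chloride | COc1ccc(C(=O)Cl)cc1 | starting material
13 | (3R,3aS,6R,7R,8aR)-3a,6-dihydroxy-6,8a-dimethyl-3-(propan-2-yl)decahydroazulen-7-yl 4-methoxybenzoate | COc1ccc(C(=O)O[C@@H]2C[C@@]3(C)CC[C@H](C(C)C)[C@@]3(O)CC[C@@]2(C)O)cc1 | target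

Total step count: 11
Longest linear sequence: 11 steps (1 to 13)

Steps most likely to fail

1. Step 5. Proton loss could occur from the methyl group or the chain CH2, giving allylic ethers that cannot rearrange. Partial ionisation of the tertiary bromide could also scramble the alkene geometry and so erode the enantiopurity of everything downstream. The fallback sets out from 4 and comes back at 6; it fixes the geometry by an anti addition to an alkyne and a coupling with retention, and it also bypasses step 4. Ozonolysis of 4 with a dye end-point (O3, CH2Cl2–MeOH, −78 °C, Sudan red; Me2S) should cleave only the two trisubstituted alkenes and leave the vinyl group, giving the lactol (5S)-5-ethenyl-5-methyloxolan-2-ol F1. Ohira–Bestmann homologation of its open hydroxy-aldehyde form (dimethyl (1-diazo-2-oxopropyl)phosphonate, K2CO3, MeOH) then gives (3S)-3-methylhept-1-en-6-yn-3-ol F2. C-methylation of the dianion (n-BuLi, 2 equiv; MeI, 1 equiv; THF–DMPU, −78 to 0 °C) gives (3S)-3-methyloct-1-en-6-yn-3-ol F3. 5-exo-dig iodoetherification (I2, NaHCO3, MeCN, 0 °C) adds oxygen and iodine anti across the alkyne, so the former alkyne methyl ends cis to the ring oxygen in (2S,5E)-2-ethenyl-5-(1-iodoethylidene)-2-methyloxolane F4. Negishi coupling of this vinyl iodide with (4-methylpent-3-en-1-yl)zinc bromide F5 (made from 5-bromo-2-methylpent-2-ene, Zn dust and LiCl in THF; coupling with Pd(PPh3)4, THF, 25–40 °C) replaces iodine with retention and delivers 6.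

2. Step 9. A tertiary, transannular hydroxyl may direct only weakly, so oxygen could be delivered to the face remote from it, and that epoxide would then be opened by the hydroxyl to a bridged ether. The fallback sets out from 9 and comes back at 13, using the same steric bias in its favour. Dihydroxylation (OsO4 cat., NMO, acetone–H2O) from the face remote from the hydroxyl and the angular methyl should give the cis diol (3R,3aS,6R,7S,8aR)-6,8a-dimethyl-3-(propan-2-yl)decahydroazulene-3a,6,7-triol F6, whose tertiary C6 hydroxyl is already placed as in the target. Mitsunobu esterification with 4-methoxybenzoic acid (PPh3, DIAD, toluene, 0 °C to rt) then inverts the secondary C7 centre and gives 13 directly.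

3. Step 7. The closure could turn stepwise and cationic, with chloride capture, proton loss to isomeric alkenes or methyl transfer from aluminium in place of the concerted hydrogen transfer. The fallback sets out from 7 and comes back at 9, making the stepwise path the intended one. Prins cyclisation with the stronger Lewis acid MeAlCl2 (2 equiv, CH2Cl2, −78 °C), with chloride transfer from aluminium to the tertiary cation, should give (3S,3aS,8aR)-3-(2-chloropropan-2-yl)-6,8a-dimethyl-2,3,4,5,8,8a-hexahydroazulen-3a(1H)-ol F7; charge attraction between the developing cation and the aluminium-bound oxygen should favour the compact transition state and hence the same cis relationship. Radical dechlorination (Bu3SnH, AIBN, toluene, 90 °C) then gives the isopropyl compound 9 without passing through 8.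

Further compounds
F1 | step 5 | (5S)-5-ethenyl-5-methyloxolan-2-ol (both anomers) | C=C[C@]1(C)CCC(O)O1
F2 | step 5 | (3S)-3-methylhept-1-en-6-yn-3-ol | C=C[C@@](C)(O)CCC#C
F3 | step 5 | (3S)-3-methyloct-1-en-6-yn-3-ol | C=C[C@@](C)(O)CCC#CC
F4 | step 5 | (2S,5E)-2-ethenyl-5-(1-iodoethylidene)-2-methyloxolane | C=C[C@]1(C)CC/C(O1)=C(/C)I
F5 | step 5 | (4-methylpent-3-en-1-yl)zinc bromide | CC(C)=CCC[Zn]Br
F6 | step 9 | (3R,3aS,6R,7S,8aR)-6,8a-dimethyl-3-(propan-2-yl)decahydroazulene-3a,6,7-triol | O[C@H]1C[C@@]2(C)CC[C@H](C(C)C)[C@@]2(O)CC[C@@]1(C)O
F7 | step 7 | (3S,3aS,8aR)-3-(2-chloropropan-2-yl)-6,8a-dimethyl-2,3,4,5,8,8a-hexahydroazulen-3a(1H)-ol | CC1=CC[C@@]2(C)CC[C@H](C(C)(C)Cl)[C@@]2(O)CC1
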